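The readings are calculated with constants of no real substance; noise was put on by code.

The slowness of the cool flasks was what let me count instead of integrate: in the north-west run the substrate still read 97.9% at 25.0 min.

| flask | substrate | temperature | remark | time |
|---|---|---|---|---|
| north-west | 0.018 M | 20 °C | run made earlier |  |
| west | 0.023 M | 45 °C | run made earlier |  |
| eta | 0.020 M | 65 °C |  | 50 min |
| alpha | 0.020 M | 25 °C |  | 50 min |
| delta | 0.012 M | 25 °C |  | 50 min |
| epsilon | 0.012 M | 65 °C |  | 50 min |

- north-west (time / min: target / %, side product / %, substrate / %): 2.00: 0, 0, 97.0; 5.00: 0.9, 0, 101.6; 10.0: 2.1, 0.3, 96.3; 25.0: 0, 0.3, 97.9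
- west (time / min: target / %, side product / %, substrate / %): 1.00: 0.9, 0, 98.4; 3.00: 4.2, 1.5, 93.1; 6.00: 9.2, 6.4, 86.8; 10.0: 11.4, 14.1, 75.8

(standard deviation of a reading: 1 percentage point)

- a species is counted by the substrate in it: one side product counts as two
- a reading or a percentage of target counts all its forms, free or not
- the share counts what is present at the end, not what went on to other products

* all flasks from highest to lowest share of target in all that became target or side product, at 50 min (eta / alpha / delta / epsilon)
* the same order at 10 min (eta / alpha / delta / epsilon)
* the share of target in all that became target or side product of the flask you put first, at 50 min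
* the share of target in all that became target or side product of the flask you put last, at 50 min

I assumed that, while substrate stays near its charge, target appears at a steady pace and is lost by reaction with substrate. That loss is pseudo-first-order, with constant λ = k × [substrate]. Writing x = λt and r for the pace at which target appears, target stands at (r/λ)(1 − e^−x). Each target lost counts as two in the side product, so side/target is ρ = 2(x − 1 + e^−x)/(1 − e^−x), which I solved for x through its near form x + x·x/6, and the share of target is 1/(1 + ρ). The share therefore depends on how many half-lives of target have passed, with τ = ln 2/λ.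

The west reading at 10.0 min had ρ = 1.24, which, with substrate taken at its charge, gave k = 4.58 L mol⁻¹ min⁻¹ at 45 °C. The north-west reading at 10.0 min had ρ = 0.143, small enough to read as x, and gave 0.794 L mol⁻¹ min⁻¹ at 20 °C. Interpolating ln k to 25 °C gave 1.13 L mol⁻¹ min⁻¹, so delta had τ = 51.3 min, x = 0.676 and a share of 57.1%.

The weak link was the cool constant, which rested on a side reading of 0.3% with a scatter of 1 percentage point. Pooling the rows at 10.0 min and 25.0 min gave 1.59 L mol⁻¹ min⁻¹, twice the first value. I could prefer neither, so I took their mean, 1.19 L mol⁻¹ min⁻¹. That gave 1.56 L mol⁻¹ min⁻¹ at 25 °C. Delta's half-life of target against substrate was then τ = 37.1 min, so x = 0.935, and I committed to a share of 48.1% for delta. Alpha's larger charge shortens τ to 22.2 min, so x = 1.56, which gives 33.9%. The rule needs substrate near its charge, so I kept it to these two flasks.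

The forecast, reasoning “heat and dilution favour target”, gave delta > epsilon > alpha > eta at 50 min and delta > alpha > epsilon > eta at 10 min. It put the first flask at 58% (45% to 72%) and the last at 33% (22% to 42%).

The flasks gave delta > epsilon > eta > alpha at 50 min and delta > alpha > epsilon > eta at 10 min, with delta at 52.3%, eta at 43.3% and alpha last at 38.3%.

    substrate + target → side product (k = 1.40 L mol⁻¹ min⁻¹, Ea = 54.0 kJ mol⁻¹)
    target → over-reaction product (k = 3.40 × 10⁻⁵ min⁻¹, Ea = 108 kJ mol⁻¹)
    substrate → target (k = 0.00120 min⁻¹, Ea = 109 kJ mol⁻¹)
    substrate + 2 target → 3 target (k = 160 L² mol⁻² min⁻¹, Ea = 44.0 kJ mol⁻¹)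
    crystals ⇌ target, rate k5*(cs5 - [target]) while solid is left; crystals form when [target] > cs5 (solubility = 6.90 mM, k = 5.00 min⁻¹)
    (constants at 25 °C)

My τ counted 1.35 half-lives for delta at 50 min, and the rule gave 48.1% against its 52.3%. For the same flask read earlier, at 30 min, my τ counts 0.809, and the rule gives 62.0% against 65.2%. Delta had not come to rest, since its substrate still stood at 92.3%. At ten times the time, 500 min, substrate falls to 29.7%, side product rises to 62.3%, target stands at 7.85%, and the share is 11.2%.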